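(Its constants were set for the occasion, and the outcome is calculated.)

substrate 0.020 M; precatalyst 2.0 µM

    substrate + enzyme → product + enzyme, rate k1*[substrate]*[enzyme]/(1 + ([substrate]/Km1)) (Km1 = 16 mM, k1 = 2.4 × 10⁵ L mol⁻¹ s⁻¹)
    precatalyst ⇌ enzyme (K2 = 0.60, k2 = 0.093 s⁻¹)

- the form that holds most of the catalyst when 20% of the substrate are converted (precatalyst / enzyme)
- its share of the catalyst then
- factor on the rate of making product when 20% of the substrate are converted if precatalyst is charged twice over
- factor on the rate when 20% of the substrate are converted if precatalyst is charged at 0.20 µM instead

Start from the easy step: divide the rate law of the first step by c(substrate) and integrate. The natural log of starting over present c(substrate), plus the c(substrate) consumed over Km, equals the rate constant times the time integral of c(enzyme). So 20% conversion in this flask costs 1.97 µM·s. Call this the enzyme exposure, the time integral of c(enzyme) needed for a given conversion.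

The enzyme comes from the precatalyst, an off-cycle form, relaxing at 0.248 s⁻¹ towards 37.5% of the charge, here 0.750 µM. Two extreme flasks can be done in the head. In the young flask c(enzyme) stays on its first slope, so exposure is slope times time squared over 2, reached at 4.60 s; that curve runs above the true one, so the real time is longer. In the late flask c(enzyme) sits on its plateau after a lag of 4.03 s, reached at 6.66 s; the exposure so reckoned runs below the true one, so the real time is shorter. Putting the mean of the two times into the exact integral, I get 5.66 s and an enzyme share of 28.3%, which leaves precatalyst 71.7%. On doubling the charge, the rate grows as its root in the young flask, 1.41, and in proportion in the late one, 2, so the factor lies between. With 0.20 µM, the exposure takes 30.3 s, longer than the lag, so the late form holds. At equal conversion the rate follows c(enzyme), so I expect a factor of 0.133.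

The forecast says precatalyst at 72%, with factors of 1.6 and 0.13, on the ground that “activation is incomplete at the base charge”. The simulation gives precatalyst at 71.7%, with factors of 1.61 and 0.132, and reaches the conversion at 5.67 s.

The run with the falling back of enzyme to precatalyst taken away gives a rate at 20% conversion of 1.30 times the actual one. Its first step is unchanged, so that run still needs 1.97 µM·s, but its enzyme climbs without the return path. The forecast's 72% does not hold in that run. At equal conversion the rate follows c(enzyme), so precatalyst in that run is down to 63.1%.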